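The target is a xenicane, and xenicane numbering is used. The 2,5-dihydrofuran (O, C3, C4, C12, C13) shares the acetal carbon C3 and C4 with the tetrahydropyran (O2, C1, C11a, C4a). It is therefore an isomer of a vinyl oxirane, namely the C12–C13 epoxide on C4 of the enol ether O2–C3=C4, as in the presumed biogenesis. Sharpless epoxidation of dienol ether 26 generates this oxirane, whose oxygen slips from C12 to C3. One operation thus grows the three-membered ring to five and sets the acetal, the C4=C12 bond, C13 and C3. The precursor is a 5-dienyl-3,4-dihydro-2H-pyran fused to a Z-cyclononene made by metathesis. C7 comes from (S)-linalool.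

Key step: step 19

Numbering: C1 (OCH2), O2, C3 (acetal CH), C4, C4a, C5, C6, C7 (methyl C18), C8, C9, C10, C11 (=C19H2), C11a. The side chain is C12, C13, C14, C15 (methyls C16, C17).

Assumption: (S)-(+)-linalool is bought in high enantiomeric purity, and the ligand enantiomer in step 9 is the one that gives the 11aR product, its sense being assigned by analogy with cyclohex-2-enone.

**Arm C5–C8 (steps 1–5)**

Step 1
Reactants: 1 (S)-(+)-linalool
Product: 2 (S)-linalool triethylsilyl ether
Conditions: TESOTf, 2,6-lutidine, CH2Cl2, −78 to 0 °C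
Reagents that add atoms: triethylsilyl triflate, CC[Si](CC)(CC)OS(=O)(=O)C(F)(F)F
Why: O-silylation of the hindered tertiary alcohol with a silyl triflate and a non-nucleophilic base leaves the chiral-pool stereocentre (the later C7) untouched.

Step 2
Reactants: 2 (S)-linalool triethylsilyl ether
Product: 3 (S)-4-methyl-4-(triethylsilyloxy)hex-5-enal
Conditions: O3 (1 equiv, Sudan red 7B end point), CH2Cl2, −78 °C; PPh3
Reagents that add atoms: ozone, [O-][O+]=O
Why: Chemoselective ozonolysis should work because the electron-rich trisubstituted alkene reacts far faster than the hindered monosubstituted vinyl group.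

Step 3
Reactants: 3 (S)-4-methyl-4-(triethylsilyloxy)hex-5-enal
Product: 4 (S,Z)-tert-butyldimethylsilyl enol ether of 3 (geometry irrelevant)
Conditions: TBSOTf, Et3N, CH2Cl2, 0 °C
Reagents that add atoms: tert-butyldimethylsilyl triflate, CC(C)(C)[Si](C)(C)OS(=O)(=O)C(F)(F)F
Why: Soft enolisation and O-silylation of the aldehyde prepares the removal of one carbon and creates no stereocentre.

Step 4
Reactants: 4 silyl enol ether of 3
Product: 5 (S)-3-methyl-3-(triethylsilyloxy)pent-4-en-1-ol
Conditions: O3 (1 equiv), CH2Cl2–MeOH, −78 °C; NaBH4, −78 °C to rt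
Reagents that add atoms: ozone, [O-][O+]=O
Why: Ozonolysis of the very electron-rich enol ether in the presence of the vinyl group, with reductive work-up, shortens the chain by one carbon to the primary alcohol.

Step 5
Reactants: 5 (S)-3-methyl-3-(triethylsilyloxy)pent-4-en-1-ol
Product: 6 (S)-5-iodo-3-methyl-3-(triethylsilyloxy)pent-1-ene
Conditions: I2, PPh3, imidazole, CH2Cl2, 0 °C
Reagents that add atoms: iodine, II
Why: Appel-type iodination of the primary alcohol proceeds under near-neutral conditions that the tertiary silyl ether tolerates.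

**Arm C9–C11, C19 (step 6)**

Step 6
Reactants: 7 2,3-dibromopropene
Product: 8 2-bromopenta-1,4-diene
Conditions: vinylmagnesium bromide, CuI (5 mol %), THF, 0 °C
Reagents that add atoms: vinylmagnesium bromide, C=C[Mg]Br
Why: Copper-catalysed allylic substitution takes place at the allylic C–Br bond only and leaves the vinylic bromide for the next metalation.

**Pyranone (steps 7–8)**

Step 7
Reactants: 9 furfuryl alcohol
Product: 10 6-hydroxy-2H-pyran-3(6H)-one (racemic lactol)
Conditions: NBS, NaHCO3, THF–H2O, 0 °C
Reagents that add atoms: water, O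
Why: In the Achmatowicz rearrangement, oxidative opening of the furan to the Z-enedione and reclosure through the carbinol oxygen give the pyranone.

Step 8
Reactants: 10 6-hydroxy-2H-pyran-3(6H)-one
Product: 11 2H-pyran-3(6H)-one
Conditions: Et3SiH, CF3CO2H, CH2Cl2, −30 to 0 °C
Reagents that add atoms: none
Why: In this ionic reduction the acid ionises the lactol to the oxocarbenium ion, which the silane reduces at the former anomeric carbon, so the only stereocentre is removed.

**Union and nine-membered ring (steps 9–12)**

Step 9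
Reactants: 8 2-bromopenta-1,4-diene; 11 2H-pyran-3(6H)-one
Product: 14 (R)-5-(penta-1,4-dien-2-yl)-3-(trimethylsilyloxy)-5,6-dihydro-2H-pyran, via Grignard reagent 12 (not isolated), via bromomagnesium enolate 13 (not isolated)
Conditions: 8, Mg, 2-MeTHF; then 11, CuBr·SMe2 (5 mol %), TADDOL-derived phosphine–phosphite ligand (6 mol %), −78 °C; then TMSCl, Et3N, DMPU, −78 °C to rt
Reagents that add atoms: chlorotrimethylsilane, C[Si](C)(C)Cl
Why: In this copper-catalysed enantioselective 1,4-addition of an alkenyl Grignard reagent to a cyclic enone, the chiral ligand sets C11a (R) and silylation locks the enolate as the C4=C4a regioisomer.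

Step 10
Reactants: 14 silyl enol ether; 6 iodide
Product: 16 (4S,5R)-5-(penta-1,4-dien-2-yl)-4-[(S)-3-methyl-3-(triethylsilyloxy)pent-4-enyl]tetrahydropyran-3-one, via lithium enolate 15 (not isolated)
Conditions: MeLi, THF, 0 °C; then 6, HMPA, −78 to −20 °C
Reagents that add atoms: none
Why: The regiospecific lithium enolate released from the silyl enol ether is alkylated anti to the C11a substituent, and the trans-diequatorial product (C4a S) is also the thermodynamic one because C4a stays epimerisable.

Step 11
Reactants: 16 diene ketone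
Product: 17 (4aS,7S,11aR,8Z)-7-methyl-11-methylene-7-(triethylsilyloxy)-1,4a,5,6,7,10,11,11a-octahydrocyclonona[c]pyran-4(3H)-one
Conditions: second-generation Grubbs catalyst (10 mol %), 1,4-benzoquinone (20 mol %), toluene (1 mM), 80 °C
Reagents that add atoms: none
Why: In this ring-closing metathesis the carbene loads on the unhindered allyl terminus and can only close onto the C8 vinyl group, the two arms are held gauche on the trans-diequatorial chair, and ring strain enforces the Z alkene.

Step 12
Reactants: 17 bicyclic ketone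
Product: 19 C3=C4 enol triflate of 17 (4aS,7S,11aR,8Z), via potassium enolate 18 (not isolated)
Conditions: KHMDS, THF, −78 °C; then N-(5-chloro-2-pyridyl)bis(trifluoromethanesulfonimide), −78 °C
Reagents that add atoms: N-(5-chloro-2-pyridyl)bis(trifluoromethanesulfonimide), O=S(=O)(N(c1ccc(Cl)cn1)S(=O)(=O)C(F)(F)F)C(F)(F)F
Why: Kinetic deprotonation by a bulky amide should take the accessible C3 methylene proton and not the flanked tertiary C4a–H, and O-triflation then fixes the enol ether O2–C3=C4 with a coupling handle on C4.

**Side chain C12–C17 (steps 13–17)**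

Step 13
Reactants: 20 methyl 2-hydroxyisobutyrate
Product: 21 methyl 2-methyl-2-(triethylsilyloxy)propanoate
Conditions: TESOTf, 2,6-lutidine, CH2Cl2, 0 °C
Reagents that add atoms: triethylsilyl triflate, CC[Si](CC)(CC)OS(=O)(=O)C(F)(F)F
Why: Silylating the tertiary alcohol blocks O15, so that only O14 can later bind titanium.

Step 14
Reactants: 21 silyloxy ester
Product: 22 4-methyl-4-(triethylsilyloxy)-1-(trimethylsilyl)pent-1-yn-3-one
Conditions: trimethylsilylacetylene, n-BuLi, THF, −78 °C; BF3·OEt2; then 21, −78 °C
Reagents that add atoms: trimethylsilylacetylene, C#C[Si](C)(C)C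
Why: The boron trifluoride mediated acylation of a lithium acetylide by an ester stops at the ynone, because the hindered tetrahedral adduct survives until the quench.

Step 15
Reactants: 22 ynone
Product: 23 (R)-4-methyl-4-(triethylsilyloxy)-1-(trimethylsilyl)pent-1-yn-3-ol
Conditions: Ru[(S,S)-TsDPEN](p-cymene) (1 mol %), i-PrOH, 25 °C
Reagents that add atoms: none
Why: In the Noyori asymmetric transfer hydrogenation of an alkynyl ketone the (S,S) catalyst places the alkyne under the arene ligand and delivers hydride to the face that gives 14R, and the neutral medium avoids silyl migration.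

Step 16
Reactants: 23 silylated propargylic alcohol
Product: 24 (R)-4-methyl-4-(triethylsilyloxy)pent-1-yn-3-ol
Conditions: AgNO3 (10 mol %), acetone–H2O, rt
Reagents that add atoms: none
Why: Silver-catalysed protiodesilylation cleaves only the alkynyl C–Si bond and generates no alkoxide that could move the triethylsilyl group from O15 to O14.

Step 17
Reactants: 24 terminal alkyne
Product: 25 (R,E)-4-methyl-1-(tributylstannyl)-4-(triethylsilyloxy)pent-1-en-3-ol
Conditions: Bu3SnH, PdCl2(PPh3)2 (2 mol %), THF, 0 °C
Reagents that add atoms: tributyltin hydride, CCCC[SnH](CCCC)CCCC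
Why: Palladium-catalysed syn hydrostannation puts tin on the terminal carbon because of the bulky carbinol side, which gives the E-vinylstannane.

**Endgame (steps 18–21)**

Step 18
Reactants: 19 enol triflate; 25 vinylstannane
Product: 26 dienol ether, which is 19 with the triflate replaced by a (1E,3R)-3-hydroxy-4-methyl-4-(triethylsilyloxy)pent-1-enyl group on C4
Conditions: Pd2(dba)3 (5 mol %), AsPh3 (20 mol %), LiCl, NMP, 40 °C; chromatography on Et3N-deactivated silica
Reagents that add atoms: none
Why: Stille coupling of an enol triflate with a vinylstannane runs under neutral conditions with retention of both alkene geometries and tolerates the free carbinol and the acid-sensitive enol ether.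

Step 19
Reactants: 26 dienol ether
Product: 28 tricyclic acetal (3S,4aS,7S,11aR,13R,14R; 7,15-bis-triethylsilyl ether of 29), via vinyl oxirane 27 (not isolated)
Conditions: Ti(OiPr)4 (20 mol %), L-(+)-diisopropyl tartrate (24 mol %), t-BuOOH (decane, 1.5 equiv), 4 Å molecular sieves, CH2Cl2, −25 to 0 °C; quench with aqueous NaOH–brine
Reagents that add atoms: tert-butyl hydroperoxide, CC(C)(C)OO
Why: The tetravalent titanium–tartrate complex binds the C14 alkoxide and delivers oxygen only to the adjacent C12=C13 bond (Sharpless asymmetric epoxidation, matched pairing of L-(+)-tartrate with the 14R carbinol, giving the erythro 12S,13S oxirane 27), so the ring alkenes, which carry no free allylic hydroxyl, stay untouched. In 27 the C12–O bond is activated vinylogously by the enol ether O2–C3=C4, so under the Lewis acid it ionises to the O2=C3–C4=C12 oxocarbenium ion and the C13 alkoxide recloses on C3, a net suprafacial 1,3-shift of oxygen that enlarges the oxirane by two atoms; the closest known reaction type is the Lewis acid or Cu(hfacac)2 catalysed vinyl oxirane to 2,5-dihydrofuran ring expansion. The only ring closed is the dihydrofuran, by 5-exo-trig attack of O13 on the C3=O2 oxocarbenium bond. C13 keeps the configuration set by the tartrate because its C–O bond is never broken, while C3 follows from the suprafacial course: in the reactive rotamer, with C13 turned towards H3, the oxirane oxygen lies over the face of C3 that gives the equatorial C3–O bond. C3 is also secured by thermodynamics, because the acetal can reopen and the planar dihydrofuran fits only an equatorial C3–O bond on the trans-fused chair. The step needs Z geometry at C4=C12 and closure by O13 rather than by O14 or an external alcohol: the first is secured by allylic strain between C13 and C4a, the second by ion-pair proximity and the faster five-membered closure, O15 being silylated.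

Step 20
Reactants: 28 tricyclic acetal
Product: 29 (8Z)-alkene triol (3S,4aS,7S,11aR,13R,14R), the 8,9-deoxy target
Conditions: TBAF, THF, 0 °C to rt
Reagents that add atoms: none
Why: Fluoride-induced cleavage of both tertiary triethylsilyl ethers takes place under basic conditions, to which the acid-labile allylic acetal is inert.

Step 21
Reactants: 29 alkene triol
Product: 30 target CNP0281409.2
Conditions: VO(acac)2 (5 mol %), t-BuOOH (1.2 equiv), 2,6-lutidine (0.2 equiv), CH2Cl2, 0 °C
Reagents that add atoms: tert-butyl hydroperoxide, CC(C)(C)OO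
Why: In this vanadium-catalysed hydroxyl-directed epoxidation the C7 vanadate ester delivers oxygen to the face of the Z C8=C9 bond syn to the C7 hydroxyl and gives the cis-epoxy alcohol (8R,9R), while C11=C19 has no directing group and the electron-poor C4=C12 bond is only homoallylic to O14.

**Compound list**

1 | (S)-(+)-linalool | C=C[C@@](C)(O)CCC=C(C)C | starting material
2 | (S)-linalool triethylsilyl ether | C=C[C@@](C)(O[Si](CC)(CC)CC)CCC=C(C)C | intermediate
3 | (S)-4-methyl-4-(triethylsilyloxy)hex-5-enal | C=C[C@@](C)(O[Si](CC)(CC)CC)CCC=O | intermediate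
4 | (S,Z)-tert-butyldimethylsilyl enol ether of 3 | C=C[C@@](C)(O[Si](CC)(CC)CC)C/C=C\O[Si](C)(C)C(C)(C)C | intermediate
5 | (S)-3-methyl-3-(triethylsilyloxy)pent-4-en-1-ol | C=C[C@@](C)(O[Si](CC)(CC)CC)CCO | intermediate
6 | (S)-5-iodo-3-methyl-3-(triethylsilyloxy)pent-1-ene | C=C[C@@](C)(O[Si](CC)(CC)CC)CCI | intermediate
7 | 2,3-dibromopropene | C=C(Br)CBr | starting material
8 | 2-bromopenta-1,4-diene | C=CCC(Br)=C | intermediate
9 | furfuryl alcohol | OCc1ccco1 | starting material
10 | 6-hydroxy-2H-pyran-3(6H)-one (racemic) | O=C1COC(O)C=C1 | intermediate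
11 | 2H-pyran-3(6H)-one | O=C1COCC=C1 | intermediate
12 | penta-1,4-dien-2-ylmagnesium bromide | C=CCC(=C)[Mg]Br | intermediate
13 | bromomagnesium enolate (11aR) | C=CCC(=C)[C@@H]1COCC(O[Mg]Br)=C1 | intermediate
14 | (R)-5-(penta-1,4-dien-2-yl)-3-(trimethylsilyloxy)-5,6-dihydro-2H-pyran | C=CCC(=C)[C@@H]1COCC(O[Si](C)(C)C)=C1 | intermediate
15 | lithium enolate (11aR) | C=CCC(=C)[C@@H]1COCC(O[Li])=C1 | intermediate
16 | (4S,5R)-5-(penta-1,4-dien-2-yl)-4-[(S)-3-methyl-3-(triethylsilyloxy)pent-4-enyl]tetrahydropyran-3-one | C=CCC(=C)[C@@H]1COCC(=O)[C@H]1CC[C@](C)(O[Si](CC)(CC)CC)C=C | intermediate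
17 | bicyclic ketone (4aS,7S,11aR,8Z): C4 ketone, C7 OTES, C11 methylene | C=C1C/C=C\[C@@](C)(O[Si](CC)(CC)CC)CC[C@@H]2C(=O)COC[C@@H]12 | intermediate
18 | potassium C3=C4 enolate of 17 | C=C1C/C=C\[C@@](C)(O[Si](CC)(CC)CC)CC[C@@H]2C(O[K])=COC[C@@H]12 | intermediate
19 | C3=C4 enol triflate of 17 | C=C1C/C=C\[C@@](C)(O[Si](CC)(CC)CC)CC[C@@H]2C(OS(=O)(=O)C(F)(F)F)=COC[C@@H]12 | intermediate
20 | methyl 2-hydroxyisobutyrate | COC(=O)C(C)(C)O | starting material
21 | methyl 2-methyl-2-(triethylsilyloxy)propanoate | COC(=O)C(C)(C)O[Si](CC)(CC)CC | intermediate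
22 | 4-methyl-4-(triethylsilyloxy)-1-(trimethylsilyl)pent-1-yn-3-one | C[Si](C)(C)C#CC(=O)C(C)(C)O[Si](CC)(CC)CC | intermediate
23 | (R)-4-methyl-4-(triethylsilyloxy)-1-(trimethylsilyl)pent-1-yn-3-ol | C[Si](C)(C)C#C[C@@H](O)C(C)(C)O[Si](CC)(CC)CC | intermediate
24 | (R)-4-methyl-4-(triethylsilyloxy)pent-1-yn-3-ol | C#C[C@@H](O)C(C)(C)O[Si](CC)(CC)CC | intermediate
25 | (R,E)-4-methyl-1-(tributylstannyl)-4-(triethylsilyloxy)pent-1-en-3-ol | CCCC[Sn](CCCC)(CCCC)/C=C/[C@@H](O)C(C)(C)O[Si](CC)(CC)CC | intermediate
26 | dienol ether (4aS,7S,11aR,14R; 8Z,12E) | C=C1C/C=C\[C@@](C)(O[Si](CC)(CC)CC)CC[C@@H]2C(/C=C/[C@@H](O)C(C)(C)O[Si](CC)(CC)CC)=COC[C@@H]12 | intermediate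
27 | vinyl oxirane, (12S,13S,14R)-12,13-epoxide of 26 | C=C1C/C=C\[C@@](C)(O[Si](CC)(CC)CC)CC[C@@H]2C([C@@H]3O[C@H]3[C@@H](O)C(C)(C)O[Si](CC)(CC)CC)=COC[C@@H]12 | intermediate
28 | tricyclic acetal, 7,15-bis(triethylsilyl) ether of 29 | C=C1C/C=C\[C@@](C)(O[Si](CC)(CC)CC)CC[C@@H]2C3=C[C@H]([C@@H](O)C(C)(C)O[Si](CC)(CC)CC)O[C@@H]3OC[C@@H]12 | intermediate
29 | (8Z)-alkene triol, 8,9-deoxy target | C=C1C/C=C\[C@@](C)(O)CC[C@@H]2C3=C[C@H]([C@@H](O)C(C)(C)O)O[C@@H]3OC[C@@H]12 | intermediate
30 | CNP0281409.2 (3S,4aS,7S,8R,9R,11aR,13R,14R) | C=C1C[C@H]2O[C@H]2[C@@](C)(O)CC[C@@H]2C3=C[C@H]([C@@H](O)C(C)(C)O)O[C@@H]3OC[C@@H]12 | target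

**Step count**

- Total step count: 21.
- Longest linear sequence: 12 steps (1–5, 10–12, 18–21).

**The three steps most likely to fail**

**Step 11, ring-closing metathesis.** Closure onto the hindered C8 vinyl group may be slow, so that oligomerisation through the allyl terminus takes over. Alternatively, a carbene that ends up on C8 may close on the C11 methylene to a seven-membered ring.

The fallback moves the closure to the end of the route and onto a free tertiary allylic alcohol. Such an alcohol is reactive enough for the first-generation Grubbs catalyst, which ignores 1,1-disubstituted alkenes. At the ketone stage the free C7 hydroxyl is not an option, because the δ-hydroxy ketone would close to a hemiketal. The fallback sets out from 16. Enolisation and triflation as in step 12 give the seco enol triflate F1, and Stille coupling with 25 gives the seco dienol ether F2. The epoxidation and ring expansion of step 19 lead, by way of the seco vinyl oxirane F3, to the seco acetal F4. Fluoride then frees the seco triol F5, and metathesis of F5 in dilute CH2Cl2 comes back to the route at 29.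

**Step 12, enol triflate.** Regiocontrol in the enolisation may be lost, because the oxygen on C3 lowers the kinetic acidity of the C3 protons and enolate equilibration favours the tetrasubstituted C4=C4a isomer.

The fallback leaves enolate chemistry for the Barton vinyl iodide synthesis. There the proton is lost from an iodinated cationic or geminal diiodide centre at C4, and loss from C3 gives the oxygen-conjugated alkene. The fallback sets out from 17. Hydrazine hydrate and Et3N in ethanol give the hydrazone F6. Iodine and 1,1,3,3-tetramethylguanidine in THF at 0 °C give the C4 vinyl iodide F7. Stille coupling of F7 with 25 under the conditions of step 18 comes back to the route at 26.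

**Step 19, epoxidation and ring expansion.** Titanium may ionise the doubly vinylogous C14 carbinol before oxygen transfer. The oxocarbenium ion may be captured by 2-propanol or the hydroperoxide, or it may close through O14 to a six-membered acetal.

The fallback sets the stereocentres on a robust fragment and generates the oxirane under base, with no oxidant or Lewis acid near the enol ether.

- 2-Methylbut-3-yn-2-ol is silylated to the silyl ether F8 and hydroxymethylated (n-BuLi, paraformaldehyde) to the propargylic alcohol F9.
- Red-Al reduces F9 to the (E)-allylic alcohol F10, and Sharpless epoxidation with L-(+)-diethyl tartrate gives the (2S,3R)-epoxy alcohol F11.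
- Oxidation (SO3·pyridine, DMSO, Et3N) gives the (2R,3R)-epoxy aldehyde F12.
- Nozaki–Hiyama–Kishi coupling of 19 with F12 (CrCl2, NiCl2 catalyst, DMF) gives the 12-hydroxy-13,14-epoxide F13 as a mixture at C12.

NaH in THF at 0 °C then triggers a Payne rearrangement. O12 attacks C13 with inversion and frees O14, which gives the alkoxides of 27 and of its C12 epimer F14. Both expand to the same dihydrofuran because C12 becomes trigonal. The fallback sets out from 19 and comes back to the route at 28.

**Further compounds**

F1 | step 11 | seco enol triflate | C=CCC(=C)[C@@H]1COC=C(OS(=O)(=O)C(F)(F)F)[C@H]1CC[C@](C)(O[Si](CC)(CC)CC)C=C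
F2 | step 11 | seco dienol ether | C=CCC(=C)[C@@H]1COC=C(/C=C/[C@@H](O)C(C)(C)O[Si](CC)(CC)CC)[C@H]1CC[C@](C)(O[Si](CC)(CC)CC)C=C
F3 | step 11 | seco vinyl oxirane | C=CCC(=C)[C@@H]1COC=C([C@@H]2O[C@H]2[C@@H](O)C(C)(C)O[Si](CC)(CC)CC)[C@H]1CC[C@](C)(O[Si](CC)(CC)CC)C=C
F4 | step 11 | seco acetal | C=CCC(=C)[C@@H]1CO[C@H]2O[C@@H]([C@@H](O)C(C)(C)O[Si](CC)(CC)CC)C=C2[C@H]1CC[C@](C)(O[Si](CC)(CC)CC)C=C
F5 | step 11 | seco triol | C=CCC(=C)[C@@H]1CO[C@H]2O[C@@H]([C@@H](O)C(C)(C)O)C=C2[C@H]1CC[C@](C)(O)C=C
F6 | step 12 | hydrazone | C=C1C/C=C\[C@@](C)(O[Si](CC)(CC)CC)CC[C@@H]2C(=NN)COC[C@@H]12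
F7 | step 12 | C4 vinyl iodide | C=C1C/C=C\[C@@](C)(O[Si](CC)(CC)CC)CC[C@@H]2C(I)=COC[C@@H]12
F8 | step 19 | silyl ether | C#CC(C)(C)O[Si](CC)(CC)CC
F9 | step 19 | propargylic alcohol | OCC#CC(C)(C)O[Si](CC)(CC)CC
F10 | step 19 | (E)-allylic alcohol | OC/C=C/C(C)(C)O[Si](CC)(CC)CC
F11 | step 19 | (2S,3R)-epoxy alcohol | OC[C@@H]1O[C@H]1C(C)(C)O[Si](CC)(CC)CC
F12 | step 19 | (2R,3R)-epoxy aldehyde | O=C[C@@H]1O[C@H]1C(C)(C)O[Si](CC)(CC)CC
F13 | step 19 | 12-hydroxy-13,14-epoxide | C=C1C/C=C\[C@@](C)(O[Si](CC)(CC)CC)CC[C@@H]2C(C(O)[C@@H]3O[C@H]3C(C)(C)O[Si](CC)(CC)CC)=COC[C@@H]12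
F14 | step 19 | C12 epimer | C=C1C/C=C\[C@@](C)(O[Si](CC)(CC)CC)CC[C@@H]2C([C@H]3O[C@H]3[C@@H](O)C(C)(C)O[Si](CC)(CC)CC)=COC[C@@H]12
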